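## Analysis of the target

Bromoiesol A, compound 14, is an achiral triaryl bis-ether in which three benzene rings, A, B and C, are joined by two oxygen atoms on adjacent carbons of the central ring B. Ring A is a phenol with OH at C1, the ether oxygen at C2 and bromine at C3 and C5; ring B carries the ring A oxygen at C1, the ring C oxygen at C2, bromine at C3, C4 and C5 and its only hydrogen at C6; ring C is a 2,4-dibromophenyl group. There are no stereocentres, so the problem is one of regiochemistry only. The sensitive groups are the seven aryl C–Br bonds, which exclude alkyllithium reagents, zerovalent palladium and hydrogenolysis once they are present, and the free phenol, which would make ring A the first ring to be brominated if it were unmasked early. The difficulty lies in the two diaryl ether bonds at ring B: they are ortho to each other, the one to ring C is flanked by the C1 oxygen and the C3 bromine, and neither ring B nor ring C carries a group that would activate it for nucleophilic aromatic substitution. The strategy rests on the triad C1(OAr)–C2(OAr)–C3(Br) of ring B: C1 with its oxygen corresponds to C3 of a 3-aryloxy-2-pyrone, and C2(O)–C3(Br) to a 1-bromo-2-aryloxyalkyne. A cycloaddition followed by decarboxylation can therefore build ring B with both crowded C–O bonds and the C3 bromine already attached.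

## Retrosynthetic reasoning

**Ring A hydroxyl.** The O–H of 14 is traced back to the formate 13 and from there to the aldehyde 12, exchanging the C1–O bond of ring A for a C1–CHO bond (Baeyer–Villiger oxidation, then formate cleavage). The cut is made here because the formyl group does three jobs earlier on: it activates the neighbouring carbon of ring A for ether formation, it deactivates ring A during bromination, and it is inert to heat. The forward steps must make the ring A carbon migrate in preference to hydrogen, which the ortho ether oxygen favours.

**Ring B bromines at C4 and C5.** The C4–Br and C5–Br bonds of 12 are cut, leading through the monobromide 11 to the aldehyde 10, whose ring B carries only the C3 bromine. These two positions are each para to one ether oxygen, so electrophilic substitution can address them. Ring A of 10 has no free position ortho or para to its oxygen, and ring C has only one hindered ortho position. This leaves the cycloaddition partners simple, at the price of relying on substrate-directed halogenation late in the route.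

**Ring B itself (key disconnection).** In 10 the bonds C1–C2 and C3–C4 of ring B are cut. This gives the pyrone ether 3, which supplies C1, C6, C5 and C4 together with the ring A oxygen, and the bromoalkynyl ether 8, which supplies C2 with the ring C oxygen and C3 with its bromine. The forward reaction is a [4+2] cycloaddition to the bridged lactone 9 followed by decarboxylative aromatisation. No ether bond has to be made on ring B: both oxygens arrive already bonded to the carbons that become C1 and C2. The forward step must deliver one regiochemistry, with the oxygen-bearing alkyne carbon joined to C3 of the pyrone.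

**Pyrone ether.** The bond between the pyrone oxygen and C2 of ring A in 3 is cut, giving the hydroxypyrone 1 and the fluoroaldehyde 2. The aryl carbon is activated by the ortho formyl group and by bromines ortho and para to it, so addition–elimination under mild base should suffice.

**Bromoalkynyl ether.** The triple bond of 8 is traced back to the (E)-dibromovinyl ether 7 by dehydrobromination. The O–C(vinyl) bond of 7 is then cut, giving the phenol 4 and tribromoethylene 5, which react by way of dibromoacetylene 6. The ring C oxygen is thus bonded to an sp carbon rather than to an unactivated aryl halide, and no organolithium reagent capable of bromine–lithium exchange is needed.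

## Alternatives that were turned down

Alternative 1: Rings A and C are both disconnected by pyrone cycloadditions, leaving ring B as the core.
- Forward key step: two molecules of 3,5-dibromo-2H-pyran-2-one A2 react with the two alkynyl ether arms of the ring B bis(alkynyl ether) A3, one arm terminal and one capped with a pinacol boronate. Each adduct aromatises by decarboxylation, forming four C–C bonds and giving the boronate A1. Oxidation of the C–B bond would then give 14.
- For it: every bromine comes from a building block, so no electrophilic bromination is run on the assembled triaryl ether. On this point it is stronger than the chosen route. A2 is also a more electron-poor diene than 3 and better matched to an ynol ether.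
- Against it: A3 is an unsymmetrical bis(ynol ether) of a tribromocatechol. Its two adjacent oxygens must be told apart and each given a different alkyne, without alkyllithium reagents, and both arms are thermally labile. Two cycloadditions must each be regioselective, and in the borylated arm the acceptor character of boron works against the polarisation by oxygen.
- Comparison: the chosen strategy needs one cycloaddition and reaches its two partners in one and two steps. It trades the certainty of Alternative 1 about bromine positions for a much shorter and more robust precursor synthesis.

Alternative 2: The three ring B bromines are disconnected to an amino group at C4.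
- Forward key step: the aniline A5 is brominated with two equivalents of N-bromosuccinimide A6 at both carbons ortho to nitrogen, giving A4. No ring closes. A Sandmeyer reaction then replaces nitrogen by bromine, and ether cleavage frees the ring A phenol.
- For it: the amino group is the strongest director in the molecule, its para position is blocked, and every step is a standard reaction type. On regiocontrol of the ring B bromination this route is stronger than the chosen one.
- Against it: nitrogen has to be brought in as a nitro group, reduced, and finally diazotised on a crowded, weakly basic 2,6-dibromoaniline. Ring A travels as an anisole whose positions ortho and para to methoxy are open to over-bromination by A6. The ring C ether bond must be made meta to nitrogen, where addition–elimination gets no help.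
- Comparison: the sequence is linear, at least as long, and builds no ring. The chosen route offers convergence and forms both ring B ether bonds without any substitution at an unactivated aryl carbon.

Alternative 3: The bond between the ring B oxygen and ring C, and the ortho C–Br bond of ring C, are cut together.
- Forward key step: the caesium salt of the phenol A8 adds to the aryne released by fluoride from the silylaryl triflate A9, at the aryne carbon para to bromine. The resulting aryl anion takes bromine from an electrophilic bromine donor, giving the methyl ether A7, which is then demethylated.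
- For it: the most hindered ether bond and a C–Br bond are made in one late, convergent operation, and the ring B bromines are already in place.
- Against it: a bromine para to the aryne bond exerts only a weak inductive bias, so the isomeric 2,5-dibromophenoxy ring is expected as well. A8 is an electron-poor phenoxide flanked on both sides, hence a poor nucleophile. The aryl anion can be protonated instead of brominated. A8 itself, a ring A–ring B ether with three contiguous bromines and a free hydroxyl, is no easier to make than the target.
- Comparison: the chosen cycloaddition is steered by the strong polarisation of an ynol ether rather than by a remote halogen, and its precursors are far simpler. Alternative 3 is the more convergent plan at the last stage.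

Key step: step 4

## Route

Assumption: the cycloadduct 9 forms as a racemate; both of its stereocentres become sp2 carbons of ring B when CO2 leaves, so its configuration has no bearing on the route.

Step 1
Reactants: 1 3-hydroxy-2H-pyran-2-one; 2 3,5-dibromo-2-fluorobenzaldehyde
Product: 3 3,5-dibromo-2-[(2-oxo-2H-pyran-3-yl)oxy]benzaldehyde
Conditions: K2CO3, dry DMF, 60 °C
Reagents that add atoms: none
Why: Nucleophilic aromatic substitution (addition–elimination): the acidic enol OH of 1 is deprotonated by carbonate and its oxygen attacks the C–F carbon of 2, which is activated by the ortho formyl group and by bromine ortho and para; the mild base and moderate temperature should spare the lactone.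

Step 2
Reactants: 4 2,4-dibromophenol; 5 tribromoethylene
Product: 7 2,4-dibromo-1-{[(E)-1,2-dibromoethenyl]oxy}benzene, via dibromoacetylene 6 (not isolated)
Conditions: K2CO3, DMF, rt → 50 °C, Ar, slow addition of 5
Reagents that add atoms: none
Why: Elimination–addition: base removes HBr from 5, the phenoxide of 4 adds to the haloalkyne 6 as it forms (6 is hazardous and must never accumulate or be isolated), and anti addition of aryloxide and proton across the triple bond should give the (E)-dibromovinyl ether; the aryl bromides are inert to carbonate.

Step 3
Reactants: 7 2,4-dibromo-1-{[(E)-1,2-dibromoethenyl]oxy}benzene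
Product: 8 2,4-dibromo-1-[(bromoethynyl)oxy]benzene
Conditions: LiN(SiMe3)2 (1.05 equiv), THF, −78 → −40 °C; cold work-up, kept in solution and used at once
Reagents that add atoms: none
Why: Base-induced dehydrobromination through the α-bromovinyl anion (E1cB type); the hindered silylamide should not exchange with aryl bromides at low temperature, and loss of bromide is irreversible whereas loss of aryloxide would only regenerate 6, which takes the phenoxide up again.

Step 4
Reactants: 3 3,5-dibromo-2-[(2-oxo-2H-pyran-3-yl)oxy]benzaldehyde; 8 2,4-dibromo-1-[(bromoethynyl)oxy]benzene
Product: 10 3,5-dibromo-2-[3-bromo-2-(2,4-dibromophenoxy)phenoxy]benzaldehyde, via bridged bicyclic lactone 9 (not isolated)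
Conditions: 8 (3 equiv, added in portions), BHT (cat.), 1,2-dichlorobenzene, 150–170 °C, sealed tube
Reagents that add atoms: none
Why: Proposed new method: the pyrone 3 serves as the electron-poor diene and the ynol ether 8 as the electron-rich dienophile in an inverse-demand [4+2] cycloaddition with an asynchronous transition state, in which the bond from pyrone C6 (largest LUMO coefficient) to the bromine-bearing alkyne carbon (largest HOMO coefficient, β to oxygen) runs ahead of the bond from pyrone C3 to the aryloxy-bearing carbon. The bridged lactone 9 should not survive, because retro-[4+2] loss of CO2 gives a benzene ring at once; ring B therefore closes by intermolecular [4+2] cycloaddition, forming two C–C bonds, and the closure is made irreversible by decarboxylative aromatisation. The closest known reaction type is the Diels–Alder reaction of 2-pyrones with ynamines, alkoxyalkynes and haloalkynes followed by CO2 extrusion to substituted benzenes; what is new is the pairing of a 3-aryloxy pyrone with a 1-bromo-2-aryloxyalkyne. The two bridgehead stereocentres of 9 vanish on aromatisation, so no stereocontrol is required. The selectivity needed is regiochemical, oxygen-bearing alkyne carbon to C3, and it is secured by the donor oxygen of 8, which polarises the triple bond toward the bromine-bearing carbon, and by the lactone carbonyl of 3, which makes C6 the electrophilic diene terminus. The aryl ynol ether has no β-hydrogen, so the ketene-forming fragmentation that limits alkyl ynol ethers on heating is closed, and without a Lewis acid the formyl group is not expected to add to the alkyne. The 3-aryloxy group raises the pyrone LUMO, hence the high temperature and the excess of 8.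

Step 5
Reactants: 10 3,5-dibromo-2-[3-bromo-2-(2,4-dibromophenoxy)phenoxy]benzaldehyde
Product: 12 3,5-dibromo-2-[3,4,5-tribromo-2-(2,4-dibromophenoxy)phenoxy]benzaldehyde, via ring B C4-bromide 11 (not isolated)
Conditions: Br2 (2.2 equiv), AcOH (anhydrous), rt → 50 °C, dark
Reagents that add atoms: bromine, BrBr
Why: Electrophilic aromatic bromination: ring A has no free position ortho or para to its oxygen and bears the formyl group, and ring C has two bromines and only one hindered ortho position, so ring B with two ether oxygens should react first; bromine is expected to enter at C4, para to the less encumbered oxygen at C1, and then at C5, para to the oxygen at C2, following the para,para pattern by which catechol diethers give their 4,5-dibromides.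

Step 6
Reactants: 12 3,5-dibromo-2-[3,4,5-tribromo-2-(2,4-dibromophenoxy)phenoxy]benzaldehyde
Product: 13 3,5-dibromo-2-[3,4,5-tribromo-2-(2,4-dibromophenoxy)phenoxy]phenyl formate
Conditions: mCPBA, CH2Cl2, rt → 40 °C
Reagents that add atoms: meta-chloroperoxybenzoic acid (mCPBA), OOC(=O)c1cccc(Cl)c1
Why: Baeyer–Villiger (Dakin-type) oxidation: the ortho ether oxygen raises the migratory aptitude of the ring A carbon above that of hydrogen, and aryl bromides and diaryl ethers are inert to the peracid.

Step 7
Reactants: 13 3,5-dibromo-2-[3,4,5-tribromo-2-(2,4-dibromophenoxy)phenoxy]phenyl formate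
Product: 14 bromoiesol A, 3,5-dibromo-2-[3,4,5-tribromo-2-(2,4-dibromophenoxy)phenoxy]phenol
Conditions: HCl (cat.), MeOH/THF, rt
Reagents that add atoms: none
Why: Acid-catalysed transesterification: aryl formates are cleaved by methanol under very mild conditions that touch neither the C–Br bonds nor the ether links, and the acidic medium keeps the product out of its oxidation-prone phenoxide form.

## Compound list

1 | 3-hydroxy-2H-pyran-2-one | O=c1occcc1O | starting material
2 | 3,5-dibromo-2-fluorobenzaldehyde | O=Cc1cc(Br)cc(Br)c1F | starting material
3 | 3,5-dibromo-2-[(2-oxo-2H-pyran-3-yl)oxy]benzaldehyde | O=Cc1cc(Br)cc(Br)c1Oc1cccoc1=O | intermediate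
4 | 2,4-dibromophenol | Oc1ccc(Br)cc1Br | starting material
5 | tribromoethylene | BrC=C(Br)Br | starting material
6 | dibromoacetylene (not isolated) | BrC#CBr | intermediate
7 | 2,4-dibromo-1-{[(E)-1,2-dibromoethenyl]oxy}benzene | Br/C=C(/Br)Oc1ccc(Br)cc1Br | intermediate
8 | 2,4-dibromo-1-[(bromoethynyl)oxy]benzene | BrC#COc1ccc(Br)cc1Br | intermediate
9 | 6-bromo-4-(2,4-dibromo-6-formylphenoxy)-5-(2,4-dibromophenoxy)-2-oxabicyclo[2.2.2]octa-5,7-dien-3-one (racemic, one enantiomer drawn; not isolated) | O=Cc1cc(Br)cc(Br)c1O[C@@]23C=C[C@@H](OC2=O)C(Br)=C3Oc1ccc(Br)cc1Br | intermediate
10 | 3,5-dibromo-2-[3-bromo-2-(2,4-dibromophenoxy)phenoxy]benzaldehyde | O=Cc1cc(Br)cc(Br)c1Oc1cccc(Br)c1Oc1ccc(Br)cc1Br | intermediate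
11 | 3,5-dibromo-2-[3,4-dibromo-2-(2,4-dibromophenoxy)phenoxy]benzaldehyde (not isolated) | O=Cc1cc(Br)cc(Br)c1Oc1ccc(Br)c(Br)c1Oc1ccc(Br)cc1Br | intermediate
12 | 3,5-dibromo-2-[3,4,5-tribromo-2-(2,4-dibromophenoxy)phenoxy]benzaldehyde | O=Cc1cc(Br)cc(Br)c1Oc1cc(Br)c(Br)c(Br)c1Oc1ccc(Br)cc1Br | intermediate
13 | 3,5-dibromo-2-[3,4,5-tribromo-2-(2,4-dibromophenoxy)phenoxy]phenyl formate | O=COc1cc(Br)cc(Br)c1Oc1cc(Br)c(Br)c(Br)c1Oc1ccc(Br)cc1Br | intermediate
14 | bromoiesol A, 3,5-dibromo-2-[3,4,5-tribromo-2-(2,4-dibromophenoxy)phenoxy]phenol | Oc1cc(Br)cc(Br)c1Oc1cc(Br)c(Br)c(Br)c1Oc1ccc(Br)cc1Br | target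

## Step count and risks

Total: 7 steps. Longest linear sequence: 6 steps (steps 2, 3, 4, 5, 6, 7, from 4 and 5). The second branch is a single step (step 1).

**Step 4 (key step, proposed new method).**
- What may go wrong: thermal self-condensation of the bromo ynol ether, or its addition to the formyl group, may outpace a cycloaddition that is slowed by the donor substituent on the diene. The material would then be consumed without closing ring B.
- Fallback: this fallback uses known chemistry only, sets out from 4 and 2 and returns to the route at 10; ring B is bought rather than built. Addition–elimination of 4 on commercial 3-bromo-2-fluorobenzaldehyde (K2CO3, DMF, 80 °C) should give 3-bromo-2-(2,4-dibromophenoxy)benzaldehyde F1. Baeyer–Villiger oxidation with mCPBA in CH2Cl2 gives 3-bromo-2-(2,4-dibromophenoxy)phenyl formate F2, and acid methanolysis gives 3-bromo-2-(2,4-dibromophenoxy)phenol F3. A second addition–elimination of F3 on 2 (K2CO3, DMF, 80 °C) gives 10, from which steps 5 to 7 follow unchanged.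

**Step 5.**
- What may go wrong: the second substitution on ring B may go to C6, ortho to the C1 oxygen, or substitution may occur at the free ortho position of ring C. Once ring B holds two bromines its advantage over ring C is small, and the C2 oxygen is twisted out of conjugation by its two neighbours.
- Fallback: this fallback sets out from 10 and returns to the route at 12; C5 is addressed by steric rather than electronic control. The aldehyde is protected with ethylene glycol and TsOH in toluene as 2-{3,5-dibromo-2-[3-bromo-2-(2,4-dibromophenoxy)phenoxy]phenyl}-1,3-dioxolane F4. C–H borylation with [Ir(OMe)(cod)]2, 4,4'-di-tert-butyl-2,2'-bipyridine and B2pin2 in THF at 60 °C should take place at C5 of ring B, the only C–H bond in the molecule with no ortho substituent, and give 2-{3-bromo-5-[2,4-dibromo-6-(1,3-dioxolan-2-yl)phenoxy]-4-(2,4-dibromophenoxy)phenyl}-4,4,5,5-tetramethyl-1,3,2-dioxaborolane F5. CuBr2 in MeOH/H2O at 80 °C then exchanges boron for bromine, giving 2-{3,5-dibromo-2-[3,5-dibromo-2-(2,4-dibromophenoxy)phenoxy]phenyl}-1,3-dioxolane F6. Aqueous HCl in THF frees 3,5-dibromo-2-[3,5-dibromo-2-(2,4-dibromophenoxy)phenoxy]benzaldehyde F7. One equivalent of Br2 in AcOH finally brominates C4, para to the C1 oxygen, to give 12.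

**Step 3.**
- What may go wrong: the vinyl anion may expel aryloxide, which lies anti to the carbanion lone pair, faster than bromide, and the bromo ynol ether may oligomerise during work-up. Little 8 would then reach step 4.
- Fallback: this fallback sets out from 4 and returns to the route at 8; it uses a precursor in which hydrogen and bromine are anti-periplanar and the aryloxy group cannot leave. The phenol 4 is formylated with acetic formic anhydride and pyridine to 2,4-dibromophenyl formate F8. Ramirez dibromomethylenation with CBr4 and PPh3 in CH2Cl2 gives 2,4-dibromo-1-[(2,2-dibromoethenyl)oxy]benzene F9. Anti elimination with LiN(SiMe3)2 in THF at −78 °C gives 8.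

**Step 1.**
- What may go wrong: displacement at the C–F carbon, which is flanked by formyl and bromine, may be slow with the weakly nucleophilic pyrone oxygen, so that base-induced opening of the lactone competes.
- Fallback: this fallback sets out from 1 and returns to the route at 3; the C–O bond is made by copper catalysis instead of addition–elimination. Commercial 2-amino-3,5-dibromobenzaldehyde is diazotised (NaNO2, H2SO4, 0 °C) and treated with KI to give 3,5-dibromo-2-iodobenzaldehyde F10. Ullmann-type coupling of 1 with F10 (CuI, picolinic acid, K3PO4, DMSO, 80 °C) should occur at the C–I bond, assisted by the ortho formyl group, and leave the C–Br bonds untouched, giving 3.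

## Further compounds

F1 | step 4 | 3-bromo-2-(2,4-dibromophenoxy)benzaldehyde | O=Cc1cccc(Br)c1Oc1ccc(Br)cc1Br
F2 | step 4 | 3-bromo-2-(2,4-dibromophenoxy)phenyl formate | O=COc1cccc(Br)c1Oc1ccc(Br)cc1Br
F3 | step 4 | 3-bromo-2-(2,4-dibromophenoxy)phenol | Oc1cccc(Br)c1Oc1ccc(Br)cc1Br
F4 | step 5 | 2-{3,5-dibromo-2-[3-bromo-2-(2,4-dibromophenoxy)phenoxy]phenyl}-1,3-dioxolane | Brc1cc(Br)c(Oc2cccc(Br)c2Oc2ccc(Br)cc2Br)c(c1)C3OCCO3
F5 | step 5 | 2-{3-bromo-5-[2,4-dibromo-6-(1,3-dioxolan-2-yl)phenoxy]-4-(2,4-dibromophenoxy)phenyl}-4,4,5,5-tetramethyl-1,3,2-dioxaborolane | Brc1cc(Br)c(Oc2cc(B4OC(C)(C)C(C)(C)O4)cc(Br)c2Oc2ccc(Br)cc2Br)c(c1)C3OCCO3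
F6 | step 5 | 2-{3,5-dibromo-2-[3,5-dibromo-2-(2,4-dibromophenoxy)phenoxy]phenyl}-1,3-dioxolane | Brc1cc(Br)c(Oc2cc(Br)cc(Br)c2Oc2ccc(Br)cc2Br)c(c1)C3OCCO3
F7 | step 5 | 3,5-dibromo-2-[3,5-dibromo-2-(2,4-dibromophenoxy)phenoxy]benzaldehyde | O=Cc1cc(Br)cc(Br)c1Oc1cc(Br)cc(Br)c1Oc1ccc(Br)cc1Br
F8 | step 3 | 2,4-dibromophenyl formate | O=COc1ccc(Br)cc1Br
F9 | step 3 | 2,4-dibromo-1-[(2,2-dibromoethenyl)oxy]benzene | BrC(Br)=COc1ccc(Br)cc1Br
F10 | step 1 | 3,5-dibromo-2-iodobenzaldehyde | O=Cc1cc(Br)cc(Br)c1I
A1 | alternative 1 | 2-{3,5-dibromo-2-[3,4,5-tribromo-2-(2,4-dibromophenoxy)phenoxy]phenyl}-4,4,5,5-tetramethyl-1,3,2-dioxaborolane | CC1(C)OB(OC1(C)C)c1cc(Br)cc(Br)c1Oc1cc(Br)c(Br)c(Br)c1Oc1ccc(Br)cc1Br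
A2 | alternative 1 | 3,5-dibromo-2H-pyran-2-one | O=c1occ(Br)cc1Br
A3 | alternative 1 | 2-{[3,4,5-tribromo-2-(ethynyloxy)phenoxy]ethynyl}-4,4,5,5-tetramethyl-1,3,2-dioxaborolane | CC1(C)OB(OC1(C)C)C#COc1cc(Br)c(Br)c(Br)c1OC#C
A4 | alternative 2 | 2,6-dibromo-3-(2,4-dibromophenoxy)-4-(2,4-dibromo-6-methoxyphenoxy)aniline | COc1cc(Br)cc(Br)c1Oc1cc(Br)c(N)c(Br)c1Oc1ccc(Br)cc1Br
A5 | alternative 2 | 3-(2,4-dibromophenoxy)-4-(2,4-dibromo-6-methoxyphenoxy)aniline | COc1cc(Br)cc(Br)c1Oc1ccc(N)cc1Oc1ccc(Br)cc1Br
A6 | alternative 2 | N-bromosuccinimide | O=C1CCC(=O)N1Br
A7 | alternative 3 | 1,5-dibromo-3-methoxy-2-[3,4,5-tribromo-2-(2,4-dibromophenoxy)phenoxy]benzene | COc1cc(Br)cc(Br)c1Oc1cc(Br)c(Br)c(Br)c1Oc1ccc(Br)cc1Br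
A8 | alternative 3 | 2,3,4-tribromo-6-(2,4-dibromo-6-methoxyphenoxy)phenol | COc1cc(Br)cc(Br)c1Oc1cc(Br)c(Br)c(Br)c1O
A9 | alternative 3 | 4-bromo-2-(trimethylsilyl)phenyl trifluoromethanesulfonate | C[Si](C)(C)c1cc(Br)ccc1OS(=O)(=O)C(F)(F)F
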